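A catalyst molecule cannot hold G and D at once, and E comes off G.Z, so the reckoning turns on how much of the catalyst stands as G.Z.

the same everywhere: G 0.20 M; D 0.400 M; Z 0.40 mM; time 25 h
- Monday's: temperature 140 °C
- Friday's: temperature 110 °C
- Wednesday's: temperature 80 °C

    D.Z + E → D.Z.E (k1 = 8.2 × 10⁻⁵ M⁻¹ s⁻¹, Ea1 = 109 kJ mol⁻¹)
    G + Z ⇌ G.Z (K2 = 3.3 M⁻¹, k2 = 0.016 M⁻¹ s⁻¹, Ea2 = 60.0 kJ mol⁻¹, ΔH2 = −35.0 kJ mol⁻¹)
    D + Z ⇌ D.Z (K3 = 19 M⁻¹, k3 = 0.047 M⁻¹ s⁻¹, Ea3 = 66.0 kJ mol⁻¹, ΔH3 = −72.0 kJ mol⁻¹)
    G.Z → Z + E (k4 = 0.0012 s⁻¹, Ea4 = 104 kJ mol⁻¹)
    D.Z → Z + Q (k5 = 0.0024 s⁻¹, Ea5 = 107 kJ mol⁻¹)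
    (constants at 110 °C)

- which flask leads in amount of E, in percent of the G charged ("all alike" within 1.5 percentage points) (Monday's / Friday's / Wednesday's / all alike)
- how much E is there at the end, in percent of the G charged: Monday's
- how much E is there at the end, in percent of the G charged: Friday's
- how much E is there at the end, in percent of the G charged: Wednesday's

- constants are those at 110 °C; use the activation energies and enthalpies for any other temperature

The first rung is the forms of the catalyst. On Wednesday's, G.Z relaxes in 15.1 min, far shorter than the asked time. So G.Z, D.Z and Z can be taken at quasi-steady state, with [G] and [D] frozen at their charges and D.Z.E left out of the balance for now.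

Per free Z, the binding number bG is the rate at which G.Z forms over the summed rates at which it leaves, back to G + Z and on to Z + E. The number bD is the same for D.Z, whose exits lead back to D + Z and on to Z + Q. On Monday's these are 0.228 and 0.996. The working share φ, G.Z as a part of the catalyst, is bG over the sum of 1, bG and bD: 10.3% there. E in percent of the G charged is then φ times the release constant of G.Z, times the catalyst charge and the time, over the G charge.

| Flask | bG | bD | φ | Release constant | E |
|---|---|---|---|---|---|
| Monday's | 0.228 | 0.996 | 10.3% | 0.0128 s⁻¹ | 23.7% |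
| Friday's | 0.529 | 3.86 | 9.82% | 0.0012 s⁻¹ | 2.12% |
| Wednesday's | 1.40 | 16.1 | 7.59% | 7.49 × 10⁻⁵ s⁻¹ | 0.102% |

From Wednesday's to Monday's the release constant gains a factor of 170, far more than the factor of 1.36 by which φ moves. The reckoning therefore ranks Monday's first.

The slower rungs test the freeze on Monday's. At the E reckoned for the end, E captures D.Z into D.Z.E on a clock of 13.3 h. At its starting rate, Monday's D charge lasts 22.6 h, less than the asked time, while G lasts 105 h. On Friday's the D clock is 162 h, longer than the asked time and longer than Monday's, so the freeze is firmer on Friday's.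

The forecast gives Monday's first, with 21%, 2.2% and 0.1%, holding that “Friday's and Wednesday's stay close to simple steady turnover”; its Monday's value lies below this reckoning.

The simulation puts Monday's first, with 21.1%, 2.21% and 0.105%.

Monday's reaches 89.0% of what the frozen φ gives, with 43.4% of the catalyst as D.Z.E at 25.0 h. The undoing of G.Z into G + Z, the back step inside bG, is together with the time given a part of what holds Monday's E at this level: without that undoing E reaches 44.3%, closing 29% of what is missing, and left ten times as long it reaches 43.6%.

Monday's flask with 0.050 M of G scales bG with [G], so φ becomes 2.78% and E 25.7% of its G charge. The simulation gives 26.9%.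

The constants used here are invented; the flask was simulated.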